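**Plan**
- Cuts, in retrosynthetic order: C1–OH (allylic selenoxide [2,3] shift); C1–C2′ of the side chain (vinylcerium + ring ketone); C4–Br with re-closure of C2–C4 to a chlorocyclopropane fused to a cyclopentanone; the cyclopropane bonds C2–C3 and C2–C4 (carbene + E-chloroalkene). Ring numbering: C1 carbinol, C3 CHCl, C4 C(CH3)Br.
- Forward: a diazoketone carbene closes the five-membered ring and the cyclopropane together as a bicyclo[3.1.0]hexan-2-one. HBr then breaks the shared C2–C4 bond, so C3 enters the ring (five → six). The side chain is joined at C1 afterwards.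
- Enabling feature: at the ketone level of C1, ring atoms C1(=O)–C2H2–C3H(Cl)–C4(CH3)(Br) are a γ-bromo-β-chloro ketone. This is the HBr homo-conjugate adduct of a cyclopropyl ketone with C3 as chlorinated apex and C4 as methylated fusion carbon. The C1 carbonyl and the three-membered ring are the helpers; the opening and the later work at C1 remove them.
- Stereochemistry: C3/C4 from ligand-controlled cyclopropanation of an E-chloroalkene (exo-Cl) and inversion at C4 in the opening; C1 from oxygen delivery anti to the axial chlorine; C5′ from CBS reduction.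

Key step: step 5

Remark on the chemistry: the sense of induction of the copper–bisoxazoline catalyst in step 4 cannot be assigned beforehand, so the ligand antipode that gives (1R,5R,6R)-7 is the one used; 21 is drawn as its expected major C1 epimer.

Step 1
Reactants: 1 pent-4-yn-1-ol
Product: 3 (4E)-5-chloro-4-methylpent-4-en-1-ol, via alkenylalane 2 (not isolated)
Conditions: Me3Al (3 equiv), Cp2ZrCl2 (0.25 equiv), CH2Cl2, 0 °C to rt; then NCS, THF, −30 to 0 °C; aq. HCl
Reagents that add atoms: trimethylaluminium C[Al](C)C; N-chlorosuccinimide O=C1CCC(=O)N1Cl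
Why: Zirconium-catalysed syn-carboalumination (Negishi) puts CH3 on the internal alkyne carbon with Al cis to it, and halogenolysis of the C–Al bond with retention fixes the E geometry (Cl cis to CH3) that later becomes the exo chlorine.

Step 2
Reactants: 3 (4E)-5-chloro-4-methylpent-4-en-1-ol
Product: 4 (4E)-5-chloro-4-methylpent-4-enoic acid
Conditions: TEMPO (0.2 equiv), PhI(OAc)2 (2.2 equiv), MeCN/H2O 1:1, rt
Reagents that add atoms: water O
Why: Oxoammonium (TEMPO) oxidation of the primary alcohol through the aldehyde hydrate to the acid, to which the vinyl chloride is inert.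

Step 3
Reactants: 4 (4E)-5-chloro-4-methylpent-4-enoic acid
Product: 6 (5E)-6-chloro-1-diazo-5-methylhex-5-en-2-one, via acid chloride 5 (not isolated)
Conditions: (COCl)2, DMF (cat.), CH2Cl2, 0 °C to rt, evaporate; CH2N2 (3 equiv), Et2O, 0 °C
Reagents that add atoms: oxalyl chloride ClC(=O)C(=O)Cl (chlorine of 5); diazomethane C=[N+]=[N-]
Why: Acylation of diazomethane by the acid chloride (first stage of the Arndt–Eistert sequence), with a second equivalent of diazomethane taking up HCl.

Step 4
Reactants: 6 (5E)-6-chloro-1-diazo-5-methylhex-5-en-2-one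
Product: 7 (1R,5R,6R)-6-chloro-5-methylbicyclo[3.1.0]hexan-2-one
Conditions: Cu(MeCN)4PF6 (5 mol %), 2,2′-(propane-2,2-diyl)bis(4-tert-butyl-4,5-dihydro-1,3-oxazole) (6 mol %), CH2Cl2, slow addition of 6, rt
Reagents that add atoms: none
Why: Intramolecular copper-carbene cyclopropanation is stereospecific, so the E alkene gives the exo chloride (Cl cis to CH3) with the cis ring fusion forced by the tether, and the chiral bisoxazoline selects the alkene face and thereby the absolute configuration.

Step 5
Reactants: 7 (1R,5R,6R)-6-chloro-5-methylbicyclo[3.1.0]hexan-2-one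
Product: 9 (3R,4R)-4-bromo-3-chloro-4-methylcyclohexan-1-one, via bromo enol 8 (not isolated)
Conditions: HBr (33% in AcOH, 1.5 equiv), CH2Cl2, −20 to 0 °C
Reagents that add atoms: hydrogen bromide Br
Why: O-Protonation of the cyclopropyl ketone makes the C1–C5 ring-fusion bond the acceptor bond of a homo-conjugate addition: bromide enters at C5, the only cyclopropane carbon that can carry charge as a tertiary centre, the C1–C5 bond breaks, and enol 8 tautomerises to 9, so the five-membered ring takes in the former apex carbon and becomes the cyclohexanone. The closest known reaction type is the hydrohalic-acid opening of cyclopropyl ketones to γ-halo ketones, in its ring-enlarging form when the distal fusion carbon is tertiary. No ring is closed by bond formation; the six-membered ring arises by heterolysis of the bond shared by the two rings of 7. The C4 bromide of 9 is set by backside attack at C5 of 7 (inversion), which with the exo chlorine gives the trans Br/Cl pair; a looser, cation-like pathway should give the same result because the neighbouring chlorine bridges and bromide again enters anti to it, and the C3 chloride is carried over untouched from C6 of 7. The step needs cleavage of the fusion bond and not of C1–C6: the σ-withdrawing chlorine on C6 weakens the distal C1–C5 bond and disfavours substitution at C6, and the methyl group on C5 stabilises the developing charge.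

Step 6
Reactants: 10 N-methoxy-N-methylacetamide, 11 2,3-dibromoprop-1-ene
Product: 13 4-bromo-N-methoxy-N-methylpent-4-enamide, via lithium enolate 12 (not isolated)
Conditions: LiN(iPr)2, THF, −78 °C; then 11, −78 to −20 °C
Reagents that add atoms: lithium diisopropylamide [Li]N(C(C)C)C(C)C (lithium of 12)
Why: Enolate alkylation (SN2) at the allylic bromide of 11, the vinylic bromide being inert.

Step 7
Reactants: 13 4-bromo-N-methoxy-N-methylpent-4-enamide, 14 isopropenylmagnesium bromide
Product: 16 6-bromo-2-methylhepta-1,6-dien-3-one, via magnesium chelate 15 (not isolated)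
Conditions: THF, −20 to 0 °C; 1 M HCl
Reagents that add atoms: none
Why: Weinreb ketone synthesis, in which the chelated tetrahedral adduct stops at single addition and releases the enone on acidic work-up.

Step 8
Reactants: 16 6-bromo-2-methylhepta-1,6-dien-3-one
Product: 17 (3R)-6-bromo-2-methylhepta-1,6-dien-3-ol
Conditions: (S)-2-methyl-CBS-oxazaborolidine (0.2 equiv), catecholborane (1.5 equiv), toluene, −78 °C; aq. work-up
Reagents that add atoms: none
Why: Corey–Bakshi–Shibata reduction with the isopropenyl group as the large substituent, so the (S)-catalyst should give the (R)-alcohol, while catecholborane at −78 °C leaves the 1,1-disubstituted alkenes alone.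

Step 9
Reactants: 17 (3R)-6-bromo-2-methylhepta-1,6-dien-3-ol
Product: 18 {[(3R)-6-bromo-2-methylhepta-1,6-dien-3-yl]oxy}(tert-butyl)dimethylsilane
Conditions: TBSCl, imidazole, DMF, rt
Reagents that add atoms: tert-butyldimethylsilyl chloride CC(C)(C)[Si](C)(C)Cl
Why: Silylation of the secondary alcohol masks it against the organometallic, PBr3 and oxidant of steps 10 to 13.

Step 10
Reactants: 18 {[(3R)-6-bromo-2-methylhepta-1,6-dien-3-yl]oxy}(tert-butyl)dimethylsilane, 9 (3R,4R)-4-bromo-3-chloro-4-methylcyclohexan-1-one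
Product: 21 (1R,3R,4R)-4-bromo-1-[(5R)-5-{[tert-butyl(dimethyl)silyl]oxy}-6-methylhepta-1,6-dien-2-yl]-3-chloro-4-methylcyclohexan-1-ol, via vinyllithium 19 (not isolated), via vinylcerium dichloride 20 (not isolated)
Conditions: t-BuLi (2 equiv), Et2O, −78 °C; CeCl3 (anhydrous), THF, −78 °C; then 9, −78 °C; aq. NH4Cl
Reagents that add atoms: tert-butyllithium [Li]C(C)(C)C (lithium of 19); cerium trichloride Cl[Ce](Cl)Cl (cerium and chlorine of 20)
Why: Bromine–lithium exchange, transmetalation to the weakly basic organocerium and carbonyl 1,2-addition, which in the Br/Cl-diaxial conformer of 9 should occur anti to the axial chlorine and give mainly the (1R) carbinol; its C1 epimer is carried along because step 11 erases this centre.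

Step 11
Reactants: 21 (1R,3R,4R)-4-bromo-1-[(5R)-5-{[tert-butyl(dimethyl)silyl]oxy}-6-methylhepta-1,6-dien-2-yl]-3-chloro-4-methylcyclohexan-1-ol
Product: 22 (3R,4R)-4-bromo-1-[(5R)-1-bromo-5-{[tert-butyl(dimethyl)silyl]oxy}-6-methylhept-6-en-2-ylidene]-3-chloro-4-methylcyclohexane (alkene isomer mixture)
Conditions: PBr3 (0.4 equiv), pyridine (cat.), Et2O, −20 to 0 °C
Reagents that add atoms: phosphorus tribromide BrP(Br)Br
Why: Allylic substitution with transposition (SN2′ type, as for tertiary vinyl carbinols going to primary allylic bromides) gives the tetrasubstituted alkene, and both C1 epimers of 21 converge on 22.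

Step 12
Reactants: 22 (3R,4R)-4-bromo-1-[(5R)-1-bromo-5-{[tert-butyl(dimethyl)silyl]oxy}-6-methylhept-6-en-2-ylidene]-3-chloro-4-methylcyclohexane
Product: 23 (3R,4R)-4-bromo-1-[(5R)-5-{[tert-butyl(dimethyl)silyl]oxy}-6-methyl-1-(phenylselanyl)hept-6-en-2-ylidene]-3-chloro-4-methylcyclohexane
Conditions: (PhSe)2, NaBH4, EtOH, 0 °C; then 22, THF, 0 °C
Reagents that add atoms: diphenyl diselenide c1ccc(cc1)[Se][Se]c1ccccc1
Why: SN2 displacement of the primary allylic bromide by the soft, non-basic selenolate, which should not touch the tertiary bromide or the secondary chloride at this temperature.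

Step 13
Reactants: 23 (3R,4R)-4-bromo-1-[(5R)-5-{[tert-butyl(dimethyl)silyl]oxy}-6-methyl-1-(phenylselanyl)hept-6-en-2-ylidene]-3-chloro-4-methylcyclohexane
Product: 26 (1S,3R,4R)-4-bromo-1-[(5R)-5-{[tert-butyl(dimethyl)silyl]oxy}-6-methylhepta-1,6-dien-2-yl]-3-chloro-4-methylcyclohexan-1-ol, via allylic selenoxide 24 (not isolated), via selenenate ester 25 (not isolated)
Conditions: mCPBA (1.05 equiv), CH2Cl2, −78 °C; then pyridine, H2O, −78 °C to rt
Reagents that add atoms: 3-chloroperoxybenzoic acid O=C(OO)c1cccc(Cl)c1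
Why: Selenide oxidation and [2,3]-sigmatropic selenoxide-to-selenenate rearrangement, an exothermic shift with an early transition state, so oxygen should reach C1 from the face anti to the axial C3 chlorine, setting (1S) (OH cis to Br) and returning the 1,1-disubstituted alkene.

Step 14
Reactants: 26 (1S,3R,4R)-4-bromo-1-[(5R)-5-{[tert-butyl(dimethyl)silyl]oxy}-6-methylhepta-1,6-dien-2-yl]-3-chloro-4-methylcyclohexan-1-ol
Product: 27 (1S,3R,4R)-4-bromo-3-chloro-1-[(5R)-5-hydroxy-6-methylhepta-1,6-dien-2-yl]-4-methylcyclohexan-1-ol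
Conditions: HF·pyridine, pyridine, THF, 0 °C to rt
Reagents that add atoms: none
Why: Buffered fluoride desilylation, mild enough not to ionise the tertiary allylic alcohol or eliminate the tertiary bromide.

**Compound list**
1 | pent-4-yn-1-ol | C#CCCCO | starting material
2 | dimethyl[(1E)-5-(dimethylalumanyloxy)-2-methylpent-1-en-1-yl]alumane | C[Al](C)/C=C(\C)CCCO[Al](C)C | intermediate
3 | (4E)-5-chloro-4-methylpent-4-en-1-ol | Cl/C=C(\C)CCCO | intermediate
4 | (4E)-5-chloro-4-methylpent-4-enoic acid | Cl/C=C(\C)CCC(=O)O | intermediate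
5 | (4E)-5-chloro-4-methylpent-4-enoyl chloride | Cl/C=C(\C)CCC(=O)Cl | intermediate
6 | (5E)-6-chloro-1-diazo-5-methylhex-5-en-2-one | Cl/C=C(\C)CCC(=O)C=[N+]=[N-] | intermediate
7 | (1R,5R,6R)-6-chloro-5-methylbicyclo[3.1.0]hexan-2-one | O=C1CC[C@@]2(C)[C@H](Cl)[C@@H]12 | intermediate
8 | (4R,5R)-4-bromo-5-chloro-4-methylcyclohex-1-en-1-ol | OC1=C[C@@H](Cl)[C@](C)(Br)CC1 | intermediate
9 | (3R,4R)-4-bromo-3-chloro-4-methylcyclohexan-1-one | O=C1CC[C@@](C)(Br)[C@H](Cl)C1 | intermediate
10 | N-methoxy-N-methylacetamide | CC(=O)N(C)OC | starting material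
11 | 2,3-dibromoprop-1-ene | C=C(Br)CBr | starting material
12 | lithium enolate of N-methoxy-N-methylacetamide | [Li]OC(=C)N(C)OC | intermediate
13 | 4-bromo-N-methoxy-N-methylpent-4-enamide | C=C(Br)CCC(=O)N(C)OC | intermediate
14 | isopropenylmagnesium bromide | C=C(C)[Mg]Br | starting material
15 | bromomagnesium salt of the tetrahedral adduct of 13 and 14 | C=C(C)C(O[Mg]Br)(CCC(Br)=C)N(C)OC | intermediate
16 | 6-bromo-2-methylhepta-1,6-dien-3-one | C=C(C)C(=O)CCC(Br)=C | intermediate
17 | (3R)-6-bromo-2-methylhepta-1,6-dien-3-ol | C=C(C)[C@H](O)CCC(Br)=C | intermediate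
18 | {[(3R)-6-bromo-2-methylhepta-1,6-dien-3-yl]oxy}(tert-butyl)dimethylsilane | C=C(C)[C@H](O[Si](C)(C)C(C)(C)C)CCC(Br)=C | intermediate
19 | [(5R)-5-{[tert-butyl(dimethyl)silyl]oxy}-6-methylhepta-1,6-dien-2-yl]lithium | C=C(C)[C@H](O[Si](C)(C)C(C)(C)C)CCC([Li])=C | intermediate
20 | dichloro[(5R)-5-{[tert-butyl(dimethyl)silyl]oxy}-6-methylhepta-1,6-dien-2-yl]cerium | C=C(C)[C@H](O[Si](C)(C)C(C)(C)C)CCC(=C)[Ce](Cl)Cl | intermediate
21 | (1R,3R,4R)-4-bromo-1-[(5R)-5-{[tert-butyl(dimethyl)silyl]oxy}-6-methylhepta-1,6-dien-2-yl]-3-chloro-4-methylcyclohexan-1-ol | C=C(C)[C@H](O[Si](C)(C)C(C)(C)C)CCC(=C)[C@@]1(O)CC[C@@](C)(Br)[C@H](Cl)C1 | intermediate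
22 | (3R,4R)-4-bromo-1-[(5R)-1-bromo-5-{[tert-butyl(dimethyl)silyl]oxy}-6-methylhept-6-en-2-ylidene]-3-chloro-4-methylcyclohexane (alkene geometry not defined) | C=C(C)[C@H](O[Si](C)(C)C(C)(C)C)CCC(CBr)=C1CC[C@@](C)(Br)[C@H](Cl)C1 | intermediate
23 | (3R,4R)-4-bromo-1-[(5R)-5-{[tert-butyl(dimethyl)silyl]oxy}-6-methyl-1-(phenylselanyl)hept-6-en-2-ylidene]-3-chloro-4-methylcyclohexane (alkene geometry not defined) | C=C(C)[C@H](O[Si](C)(C)C(C)(C)C)CCC(C[Se]c2ccccc2)=C1CC[C@@](C)(Br)[C@H](Cl)C1 | intermediate
24 | selenoxide of 23 (mixture at selenium) | C=C(C)[C@H](O[Si](C)(C)C(C)(C)C)CCC(C[Se](=O)c2ccccc2)=C1CC[C@@](C)(Br)[C@H](Cl)C1 | intermediate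
25 | benzeneselenenate ester of 26 (O–SePh on C1) | C=C(C)[C@H](O[Si](C)(C)C(C)(C)C)CCC(=C)[C@]1(O[Se]c2ccccc2)CC[C@@](C)(Br)[C@H](Cl)C1 | intermediate
26 | (1S,3R,4R)-4-bromo-1-[(5R)-5-{[tert-butyl(dimethyl)silyl]oxy}-6-methylhepta-1,6-dien-2-yl]-3-chloro-4-methylcyclohexan-1-ol | C=C(C)[C@H](O[Si](C)(C)C(C)(C)C)CCC(=C)[C@]1(O)CC[C@@](C)(Br)[C@H](Cl)C1 | intermediate
27 | (1S,3R,4R)-4-bromo-3-chloro-1-[(5R)-5-hydroxy-6-methylhepta-1,6-dien-2-yl]-4-methylcyclohexan-1-ol | C=C(C)[C@H](O)CCC(=C)[C@]1(O)CC[C@@](C)(Br)[C@H](Cl)C1 | target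

**Totals and risks**
Total: 14 steps. Longest linear sequence: 10 steps (steps 1 to 5 and 10 to 14).

Step 5. The newly formed tertiary bromide may lose HBr (E1, onward to the enone and 4-methylphenol), or bromide and chloride may exchange places through the chloronium ion under the acidic, bromide-rich conditions. The fallback separates ring expansion from bromide introduction. Setting out from 7, HClO4 (cat.) in acetone–water at 0 °C opens the fusion bond with water as nucleophile to give the chlorohydrin ketone (3R,4R)-3-chloro-4-hydroxy-4-methylcyclohexan-1-one F1, with OH anti to Cl. Brief exposure of F1 to anhydrous HBr in CH2Cl2 at −40 °C replaces the tertiary hydroxyl with retention, through participation of the anti chlorine, and returns to 9.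

Step 4. The copper carbene may discriminate the faces of the trisubstituted chloroalkene poorly, or insert into C–H bonds. The fallback takes the absolute configuration from an enzymatic resolution. Setting out from 6, Rh2(OAc)4 (1 mol %, CH2Cl2) gives the racemic ketone, that is 7 together with its mirror image (1S,5S,6S)-6-chloro-5-methylbicyclo[3.1.0]hexan-2-one F2. NaBH4 (MeOH, −20 °C) reduces both from the convex face to the cis alcohols (1R,2S,5R,6R)-6-chloro-5-methylbicyclo[3.1.0]hexan-2-ol F3 and (1S,2R,5S,6S)-6-chloro-5-methylbicyclo[3.1.0]hexan-2-ol F4. Candida antarctica lipase B with vinyl acetate should acylate the (2R) alcohol to (1S,2R,5S,6S)-6-chloro-5-methylbicyclo[3.1.0]hexan-2-yl acetate F5 and leave F3. After separation, F3 is oxidised with Dess–Martin periodinane and the route is rejoined at 7.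

Step 13. Oxygen delivery in the sigmatropic shift may show poor facial selectivity, or the oxidant may attack the side-chain alkenes. The fallback makes the C1–O bond by nucleophilic epoxidation and the alkene by a Wharton transposition. Setting out from 22, N-methylmorpholine N-oxide (MeCN, rt; Ganem oxidation) converts the primary allylic bromide into the enal (5R)-2-[(3R,4R)-4-bromo-3-chloro-4-methylcyclohexylidene]-5-{[tert-butyl(dimethyl)silyl]oxy}-6-methylhept-6-enal F6. H2O2/NaHCO3 (MeOH, 0 °C) adds hydroperoxide to the ring carbon anti to the axial chlorine and closes the spiro-epoxy aldehyde 6-bromo-5-chloro-6-methyl-2-[(3R)-3-{[tert-butyl(dimethyl)silyl]oxy}-4-methylpent-4-en-1-yl]-1-oxaspiro[2.5]octane-2-carbaldehyde F7 (epoxide oxygen cis to Br). N2H4·H2O with AcOH (MeOH, 0 °C to rt) then gives the tertiary allylic alcohol, and the route is rejoined at 26.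

Further compounds
F1 | step 5 | (3R,4R)-3-chloro-4-hydroxy-4-methylcyclohexan-1-one | O=C1CC[C@@](C)(O)[C@H](Cl)C1
F2 | step 4 | (1S,5S,6S)-6-chloro-5-methylbicyclo[3.1.0]hexan-2-one | O=C1CC[C@]2(C)[C@@H](Cl)[C@H]12
F3 | step 4 | (1R,2S,5R,6R)-6-chloro-5-methylbicyclo[3.1.0]hexan-2-ol | O[C@H]1CC[C@@]2(C)[C@H](Cl)[C@@H]12
F4 | step 4 | (1S,2R,5S,6S)-6-chloro-5-methylbicyclo[3.1.0]hexan-2-ol | O[C@@H]1CC[C@]2(C)[C@@H](Cl)[C@H]12
F5 | step 4 | (1S,2R,5S,6S)-6-chloro-5-methylbicyclo[3.1.0]hexan-2-yl acetate | CC(=O)O[C@@H]1CC[C@]2(C)[C@@H](Cl)[C@H]12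
F6 | step 13 | (5R)-2-[(3R,4R)-4-bromo-3-chloro-4-methylcyclohexylidene]-5-{[tert-butyl(dimethyl)silyl]oxy}-6-methylhept-6-enal | C=C(C)[C@H](O[Si](C)(C)C(C)(C)C)CCC(C=O)=C1CC[C@@](C)(Br)[C@H](Cl)C1
F7 | step 13 | 6-bromo-5-chloro-6-methyl-2-[(3R)-3-{[tert-butyl(dimethyl)silyl]oxy}-4-methylpent-4-en-1-yl]-1-oxaspiro[2.5]octane-2-carbaldehyde (epoxide oxygen cis to Br; mixture at the aldehyde-bearing carbon) | C=C(C)[C@H](O[Si](C)(C)C(C)(C)C)CCC1(C=O)O[C@]12CC[C@@](C)(Br)[C@H](Cl)C2
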